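**Plan**

Numbering: tetralin C1 (carbinol) to C4 (diarylmethine), C4a and C8a; ring A is the benzene ring, ring B the saturated ring; naphthalene atoms carry primes. C1 and C4 are both benzylic and sit on the neighbouring ring A carbons C8a and C4a, the imprint of a hydroxy-ortho-quinodimethane C1=C8a–C4a=C4 that has taken up a two-carbon dienophile.
Retrosynthesis: the C1 carbinol is traced to the C1 ketone, a helper carboxyl is put back on C2, and C1–C2 and C3–C4 are cut together to a 2-(naphthylmethyl)-3-methoxybenzaldehyde and an acrylimide; last, the C2'–CH2 bond is cut to 8-methoxy-1-naphthol and 2-bromo-6-methoxybenzaldehyde.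
Forward: the diarylmethane is joined first (ortho-hydroxyalkylation, ionic reduction), the aldehyde is installed by bromine–lithium exchange, ring B is closed in one photochemical [4+2] step, and the helper carboxyl leaves by oxidation to the β-keto acid and loss of CO2.
Stereochemistry: C4 comes from the chiral titanium TADDOLate in the cycloaddition; C1 is set last by catalyst-controlled transfer hydrogenation of the (4R)-tetralone, which should give the 1,4-trans (1S,4R) target.

Key step: step 6

Remark: the sense of induction of the titanium TADDOLate on this new substrate class cannot be derived from precedent; the route is written with whichever antipode of the ligand gives the (4R) series.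

**Route**

Step 1
Reactants: 1 8-methoxynaphthalen-1-ol; 2 2-bromo-6-methoxybenzaldehyde
Product: 4 rac-2-[(2-bromo-6-methoxyphenyl)(hydroxy)methyl]-8-methoxynaphthalen-1-ol, via bromomagnesium naphthoxide 3 (not isolated)
Conditions: EtMgBr (1.0 equiv), Et2O, 0 °C; evaporate, PhMe; 2, rt; 1 M HCl
Reagents that add atoms: none
Why: Magnesium-phenoxide-directed ortho-hydroxyalkylation (Casiraghi reaction): in a non-coordinating solvent the aldehyde binds to the magnesium of naphthoxide 3 and is delivered through a six-membered cyclic transition state to C2', the only free ortho carbon, so the para carbon C4' is not attacked, and the two ortho substituents of 2 slow a second arylation of the benzhydrol, whose new stereocentre is of no consequence because it is removed in step 2.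

Step 2
Reactants: 4 rac-2-[(2-bromo-6-methoxyphenyl)(hydroxy)methyl]-8-methoxynaphthalen-1-ol
Product: 5 2-[(2-bromo-6-methoxyphenyl)methyl]-8-methoxynaphthalen-1-ol
Conditions: Et3SiH, TFA, CH2Cl2, 0 °C
Reagents that add atoms: none
Why: Ionic hydrogenation: the benzhydrol, flanked by an ortho-hydroxy and an ortho-methoxy aryl group, ionises in TFA to an ortho-quinone methide/diarylmethyl cation that should take hydride from Et3SiH faster than it can alkylate a second naphthol, while the aryl bromide and the methyl ethers are inert.

Step 3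
Reactants: 5 2-[(2-bromo-6-methoxyphenyl)methyl]-8-methoxynaphthalen-1-ol
Product: 7 2-[(2-bromo-6-methoxyphenyl)methyl]-8-methoxy-1-(methoxymethoxy)naphthalene, via sodium naphthoxide 6 (not isolated)
Conditions: NaH, DMF, 0 °C; MOMCl, 0 °C to rt
Reagents that add atoms: chloromethyl methyl ether (MOMCl), COCCl
Why: Williamson etherification: NaH in DMF breaks the peri hydrogen bond and gives the free naphthoxide 6, which is alkylated on oxygen by the highly reactive α-chloro ether; the MOM acetal is chosen because it survives n-BuLi, titanium alkoxides, LiOOH and the periodinane and is removed by mild acid at the ketone stage.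

Step 4
Reactants: 7 2-[(2-bromo-6-methoxyphenyl)methyl]-8-methoxy-1-(methoxymethoxy)naphthalene
Product: 9 3-methoxy-2-{[8-methoxy-1-(methoxymethoxy)naphthalen-2-yl]methyl}benzaldehyde, via aryllithium 8 (not isolated)
Conditions: n-BuLi, THF, −78 °C; DMF, −78 to 0 °C; H2O
Reagents that add atoms: N,N-dimethylformamide (DMF), CN(C)C=O
Why: Bromine–lithium exchange followed by formylation with DMF (Bouveault aldehyde synthesis): at −78 °C exchange is far faster than deprotonation of the diarylmethane CH2 or ortho-lithiation next to the MOM ether, and the tetrahedral amino alkoxide releases the aldehyde only on aqueous work-up, so no second addition occurs.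

Step 5
Reactants: 10 1,3-oxazolidin-2-one; 11 acryloyl chloride
Product: 13 3-acryloyl-1,3-oxazolidin-2-one, via N-bromomagnesio oxazolidinone 12 (not isolated)
Conditions: MeMgBr, THF, 0 °C; 11, −78 to 0 °C
Reagents that add atoms: none
Why: N-Acylation of a carbamate salt with an acid chloride: the magnesium salt 12 is nucleophilic enough at nitrogen to be acylated at low temperature but too weakly basic to start conjugate addition or anionic polymerisation of the acrylate.

Step 6
Reactants: 9 3-methoxy-2-{[8-methoxy-1-(methoxymethoxy)naphthalen-2-yl]methyl}benzaldehyde; 13 3-acryloyl-1,3-oxazolidin-2-one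
Product: 15 3-{[(1R,2R,4R)-1-hydroxy-5-methoxy-4-[8-methoxy-1-(methoxymethoxy)naphthalen-2-yl]-1,2,3,4-tetrahydronaphthalen-2-yl]carbonyl}-1,3-oxazolidin-2-one, via (E)-dienol 14 (not isolated)
Conditions: Ti(Oi-Pr)4 (1.2 equiv), TADDOL [trans-2,2-dimethyl-α,α,α',α'-tetraphenyl-1,3-dioxolane-4,5-dimethanol] (1.3 equiv, enantiomer chosen for the C4 configuration of 15), PhMe, rt, i-PrOH stripped in vacuo; 9, 13 (3 equiv), 4 Å MS, PhMe, hν (365 nm LED), 0 °C, Ar; aq. NaHCO3
Reagents that add atoms: none
Why: Proposed new method: excitation of the aldehyde n,π* band of 9 at 365 nm, where the dialkoxynaphthalene should absorb little, is followed by 1,5-hydrogen transfer from the doubly benzylic C4 methylene to the carbonyl oxygen through a six-membered transition state, and the biradical collapses to the (E)-dienol 14 (C1=C8a–C4a=C4), which is captured on titanium as a dienolate and adds the titanium-bound acrylimide 13. The closest known reaction type is the photoenolisation/Diels–Alder reaction of 2-methylbenzaldehydes made enantioselective by titanium TADDOLates, together with the classical photoenolisation of 2-benzyl aryl ketones; new is the diarylmethane bearing a naphthalene that can accept triplet energy, an event expected only to cost photons because the naphthalene triplet should return 9 unchanged while the weak doubly benzylic C–H bond keeps hydrogen transfer fast. Ring B closes in a suprafacial [4+2] cycloaddition that forms C1–C2 and C3–C4 in one operation, the acrylimide β-carbon (C3) bonding to C4, the diene terminus remote from oxygen that carries the largest HOMO coefficient. C4 is set by the diene face left open by the TADDOLate while titanium holds both the dienolate oxygen and the chelating imide, C1 follows from attack on that same face of a dienol whose oxygen points outward, and C2 from the endo, titanium-bridged placement of the acyl group beside the C1 oxygen, which together should give the all-cis (1R,2R,4R) adduct. The step needs ortho regiochemistry, a uniform naphthyl-outward diene geometry and enantiofacial selection; the first rests on the polarised hydroxy-diene and the titanium bridge, the second on the inside position at C4 being blocked by the inward hydrogen at C1, and the third on the ligand, and because C1 and C2 are erased in steps 7 and 8 only the C4 configuration has to be uniform.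

Step 7
Reactants: 15 3-{[(1R,2R,4R)-1-hydroxy-5-methoxy-4-[8-methoxy-1-(methoxymethoxy)naphthalen-2-yl]-1,2,3,4-tetrahydronaphthalen-2-yl]carbonyl}-1,3-oxazolidin-2-one
Product: 17 (1R,2R,4R)-1-hydroxy-5-methoxy-4-[8-methoxy-1-(methoxymethoxy)naphthalen-2-yl]-1,2,3,4-tetrahydronaphthalene-2-carboxylic acid, via peroxy acid 16 (not isolated)
Conditions: LiOH, H2O2, THF/H2O (3:1), 0 °C; aq. Na2SO3; 1 M HCl to pH 3, 0 °C
Reagents that add atoms: hydrogen peroxide, OO
Why: Hydroperoxide cleavage of an N-acyloxazolidinone: the small, highly nucleophilic HOO− attacks the exocyclic carbonyl, the peroxy acid 16 is reduced by sulfite, and at 0 °C the β-hydroxy acid is not expected to undergo retro-aldol opening of ring B; the configurations at C1, C2 and C4 are carried over unchanged.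

Step 8
Reactants: 17 (1R,2R,4R)-1-hydroxy-5-methoxy-4-[8-methoxy-1-(methoxymethoxy)naphthalen-2-yl]-1,2,3,4-tetrahydronaphthalene-2-carboxylic acid
Product: 19 (4R)-5-methoxy-4-[8-methoxy-1-(methoxymethoxy)naphthalen-2-yl]-3,4-dihydronaphthalen-1(2H)-one, via keto acid 18 (not isolated)
Conditions: Dess–Martin periodinane, CH2Cl2, 0 °C to rt; solvent exchange to PhMe, 80 °C
Reagents that add atoms: none
Why: Dess–Martin oxidation of the secondary benzylic alcohol followed by thermal decarboxylation of the β-keto acid 18 through its six-membered cyclic transition state removes the helper carbon together with the C1 and C2 stereocentres, so every C1/C2 diastereomer of the adduct converges on one ketone, while C4 is not α to the carbonyl and keeps its configuration; partial loss of the MOM group to the acetic acid set free would be harmless because step 9 removes it anyway.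

Step 9
Reactants: 19 (4R)-5-methoxy-4-[8-methoxy-1-(methoxymethoxy)naphthalen-2-yl]-3,4-dihydronaphthalen-1(2H)-one
Product: 20 (4R)-4-(1-hydroxy-8-methoxynaphthalen-2-yl)-5-methoxy-3,4-dihydronaphthalen-1(2H)-one
Conditions: 3 M HCl in MeOH, THF, rt to 40 °C
Reagents that add atoms: none
Why: Acid-catalysed acetal exchange (MOM ether cleavage) with methanol as acceptor: it is placed at the ketone stage because neither the aryl ketone nor the non-enolisable C4 centre is acid-sensitive, whereas the benzylic C1 alcohol of the target could ionise under the same conditions.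

Step 10
Reactants: 20 (4R)-4-(1-hydroxy-8-methoxynaphthalen-2-yl)-5-methoxy-3,4-dihydronaphthalen-1(2H)-one
Product: 21 (1S,4R)-4-(1-hydroxy-8-methoxynaphthalen-2-yl)-5-methoxy-1,2,3,4-tetrahydronaphthalen-1-ol
Conditions: RuCl[(S,S)-TsDPEN](p-cymene) (2 mol %), HCO2H/Et3N (5:2), EtOAc, 30 °C
Reagents that add atoms: none
Why: Noyori asymmetric transfer hydrogenation of an aryl ketone: hydride and proton are passed from the Ru–H/N–H pair through a six-membered transition state in which ring A lies under the p-cymene ligand, an arrangement that with the (S,S)-ligand converts 1-tetralones into (S)-carbinols, so that the catalyst rather than the remote C4 centre should decide the face and give the (1S,4R) trans isomer; the free naphthol and the methyl ethers are tolerated.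

**Compound list**

1 | 8-methoxynaphthalen-1-ol | COc1cccc2cccc(O)c12 | starting material
2 | 2-bromo-6-methoxybenzaldehyde | COc1cccc(Br)c1C=O | starting material
3 | bromomagnesium 8-methoxynaphthalen-1-olate | COc1cccc2cccc(O[Mg]Br)c12 | intermediate
4 | rac-2-[(2-bromo-6-methoxyphenyl)(hydroxy)methyl]-8-methoxynaphthalen-1-ol | COc1cccc(Br)c1C(O)c1ccc2cccc(OC)c2c1O | intermediate
5 | 2-[(2-bromo-6-methoxyphenyl)methyl]-8-methoxynaphthalen-1-ol | COc1cccc(Br)c1Cc1ccc2cccc(OC)c2c1O | intermediate
6 | sodium 2-[(2-bromo-6-methoxyphenyl)methyl]-8-methoxynaphthalen-1-olate | COc1cccc(Br)c1Cc1ccc2cccc(OC)c2c1[O-].[Na+] | intermediate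
7 | 2-[(2-bromo-6-methoxyphenyl)methyl]-8-methoxy-1-(methoxymethoxy)naphthalene | COc1cccc(Br)c1Cc1ccc2cccc(OC)c2c1OCOC | intermediate
8 | (3-methoxy-2-{[8-methoxy-1-(methoxymethoxy)naphthalen-2-yl]methyl}phenyl)lithium | COc1cccc([Li])c1Cc1ccc2cccc(OC)c2c1OCOC | intermediate
9 | 3-methoxy-2-{[8-methoxy-1-(methoxymethoxy)naphthalen-2-yl]methyl}benzaldehyde | COc1cccc(C=O)c1Cc1ccc2cccc(OC)c2c1OCOC | intermediate
10 | 1,3-oxazolidin-2-one | O=C1NCCO1 | starting material
11 | acryloyl chloride (prop-2-enoyl chloride) | C=CC(Cl)=O | starting material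
12 | 3-(bromomagnesio)-1,3-oxazolidin-2-one | O=C1OCCN1[Mg]Br | intermediate
13 | 3-acryloyl-1,3-oxazolidin-2-one | C=CC(=O)N1CCOC1=O | intermediate
14 | (E)-{(6Z)-5-methoxy-6-{[8-methoxy-1-(methoxymethoxy)naphthalen-2-yl]methylidene}cyclohexa-2,4-dien-1-ylidene}methanol (hydroxy-ortho-quinodimethane of 9, hydroxyl and naphthyl both outward) | COC1=CC=C\C(=C/O)\C1=C\c1ccc2cccc(OC)c2c1OCOC | intermediate
15 | 3-{[(1R,2R,4R)-1-hydroxy-5-methoxy-4-[8-methoxy-1-(methoxymethoxy)naphthalen-2-yl]-1,2,3,4-tetrahydronaphthalen-2-yl]carbonyl}-1,3-oxazolidin-2-one (all-cis) | COc1cccc2c1[C@@H](c1ccc3cccc(OC)c3c1OCOC)C[C@@H](C(=O)N1CCOC1=O)[C@H]2O | intermediate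
16 | (1R,2R,4R)-1-hydroxy-5-methoxy-4-[8-methoxy-1-(methoxymethoxy)naphthalen-2-yl]-1,2,3,4-tetrahydronaphthalene-2-carboperoxoic acid | COc1cccc2c1[C@@H](c1ccc3cccc(OC)c3c1OCOC)C[C@@H](C(=O)OO)[C@H]2O | intermediate
17 | (1R,2R,4R)-1-hydroxy-5-methoxy-4-[8-methoxy-1-(methoxymethoxy)naphthalen-2-yl]-1,2,3,4-tetrahydronaphthalene-2-carboxylic acid | COc1cccc2c1[C@@H](c1ccc3cccc(OC)c3c1OCOC)C[C@@H](C(=O)O)[C@H]2O | intermediate
18 | (4R)-5-methoxy-4-[8-methoxy-1-(methoxymethoxy)naphthalen-2-yl]-1-oxo-1,2,3,4-tetrahydronaphthalene-2-carboxylic acid (C2 labile, not defined) | COc1cccc2c1[C@@H](c1ccc3cccc(OC)c3c1OCOC)CC(C(=O)O)C2=O | intermediate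
19 | (4R)-5-methoxy-4-[8-methoxy-1-(methoxymethoxy)naphthalen-2-yl]-3,4-dihydronaphthalen-1(2H)-one | COc1cccc2c1[C@@H](c1ccc3cccc(OC)c3c1OCOC)CCC2=O | intermediate
20 | (4R)-4-(1-hydroxy-8-methoxynaphthalen-2-yl)-5-methoxy-3,4-dihydronaphthalen-1(2H)-one | COc1cccc2c1[C@@H](c1ccc3cccc(OC)c3c1O)CCC2=O | intermediate
21 | (1S,4R)-4-(1-hydroxy-8-methoxynaphthalen-2-yl)-5-methoxy-1,2,3,4-tetrahydronaphthalen-1-ol | COc1cccc2c1[C@@H](c1ccc3cccc(OC)c3c1O)CC[C@@H]2O | target

**Step count**

Total: 10 steps. Longest linear sequence: 9 steps (steps 1 to 4 and 6 to 10, from 1 or 2); step 5 is a one-step side branch.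

**Steps most likely to fail**

Step 6. Three processes may defeat it. Triplet energy transfer from the excited aldehyde to the naphthalene may outrun hydrogen transfer, so that the dienol forms too slowly. The diene geometry at C4 may be eroded by allylic 1,3-strain between the outward naphthyl group and the C5 methoxy group. The facial selection by the ligand may be poor, or the imide may be lost to alcoholysis on titanium. The fallback makes the same two bonds in the ground state by an anionic Michael–Dieckmann (Staunton–Weinreb) annulation and uses only known chemistry. It sets out from bromide 7: aryllithium 8 is quenched with methyl chloroformate instead of DMF to give methyl 3-methoxy-2-{[8-methoxy-1-(methoxymethoxy)naphthalen-2-yl]methyl}benzoate F1. LiN(i-Pr)2 in THF at −78 °C removes a doubly benzylic proton ortho to the ester. The anion adds to methyl acrylate (C3–C4) and the ester enolate closes onto the benzoate (C1–C2), giving methyl rac-5-methoxy-4-[8-methoxy-1-(methoxymethoxy)naphthalen-2-yl]-1-oxo-1,2,3,4-tetrahydronaphthalene-2-carboxylate F2. Krapcho dealkoxycarbonylation (LiCl, wet DMSO, 140 °C) should give rac-5-methoxy-4-[8-methoxy-1-(methoxymethoxy)naphthalen-2-yl]-3,4-dihydronaphthalen-1(2H)-one F3, and the conditions of step 9 rac-4-(1-hydroxy-8-methoxynaphthalen-2-yl)-5-methoxy-3,4-dihydronaphthalen-1(2H)-one F4. The transfer hydrogenation of step 10 then serves as a divergent reduction of the racemate: the (S,S)-catalyst is expected to turn both enantiomers into (1S)-carbinols. The (4R)-ketone gives 21, and the (4S)-ketone gives the cis diastereomer (1S,4S)-4-(1-hydroxy-8-methoxynaphthalen-2-yl)-5-methoxy-1,2,3,4-tetrahydronaphthalen-1-ol F5, which is removed by chromatography. The fallback comes back to the route at 21, at the price of half the material.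

Step 1. The peri methoxy group may chelate magnesium and the doubly ortho-substituted aldehyde may add sluggishly. Attack may stray to the para carbon C4', or the benzhydrol may ionise and arylate a second naphthoxide. The fallback reverses the roles by directed ortho-metalation and sets out from naphthol 1. NaH/MOMCl in DMF gives 1-methoxy-8-(methoxymethoxy)naphthalene F6. n-BuLi/TMEDA in Et2O at 0 °C lithiates ortho to the MOM ether to give [8-methoxy-1-(methoxymethoxy)naphthalen-2-yl]lithium F7. This adds to aldehyde 2 at −78 °C to give rac-(2-bromo-6-methoxyphenyl)[8-methoxy-1-(methoxymethoxy)naphthalen-2-yl]methanol F8. Et3SiH/TFA as in step 2 reduces the carbinol and at the same time cleaves the MOM ether, so the fallback comes back to the route at 5.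

Step 10. The pseudo-axial C4 naphthyl group may bias hydride delivery towards the cis carbinol strongly enough to oppose the catalyst (mismatched pairing), which would give poor diastereoselectivity or slow reduction. The fallback uses that substrate bias and then inverts C1; it sets out from ketone 19. LiBH(s-Bu)3 (L-Selectride) in THF at −78 °C should attack anti to the naphthyl group and give the cis alcohol (1R,4R)-5-methoxy-4-[8-methoxy-1-(methoxymethoxy)naphthalen-2-yl]-1,2,3,4-tetrahydronaphthalen-1-ol F9. Mitsunobu inversion (4-nitrobenzoic acid, PPh3, DIAD, THF, 0 °C) gives (1S,4R)-5-methoxy-4-[8-methoxy-1-(methoxymethoxy)naphthalen-2-yl]-1,2,3,4-tetrahydronaphthalen-1-yl 4-nitrobenzoate F10. HCl in MeOH removes the MOM group while the electron-poor ester shields C1 from ionisation, giving (1S,4R)-4-(1-hydroxy-8-methoxynaphthalen-2-yl)-5-methoxy-1,2,3,4-tetrahydronaphthalen-1-yl 4-nitrobenzoate F11. K2CO3 in MeOH at rt then releases the carbinol, and the fallback comes back to the route at 21.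

**Further compounds**

F1 | step 6 | methyl 3-methoxy-2-{[8-methoxy-1-(methoxymethoxy)naphthalen-2-yl]methyl}benzoate | COC(=O)c1cccc(OC)c1Cc1ccc2cccc(OC)c2c1OCOC
F2 | step 6 | methyl rac-5-methoxy-4-[8-methoxy-1-(methoxymethoxy)naphthalen-2-yl]-1-oxo-1,2,3,4-tetrahydronaphthalene-2-carboxylate | COC(=O)C1CC(c2ccc3cccc(OC)c3c2OCOC)c2c(OC)cccc2C1=O
F3 | step 6 | rac-5-methoxy-4-[8-methoxy-1-(methoxymethoxy)naphthalen-2-yl]-3,4-dihydronaphthalen-1(2H)-one | COc1cccc2c1C(c1ccc3cccc(OC)c3c1OCOC)CCC2=O
F4 | step 6 | rac-4-(1-hydroxy-8-methoxynaphthalen-2-yl)-5-methoxy-3,4-dihydronaphthalen-1(2H)-one | COc1cccc2c1C(c1ccc3cccc(OC)c3c1O)CCC2=O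
F5 | step 6 | (1S,4S)-4-(1-hydroxy-8-methoxynaphthalen-2-yl)-5-methoxy-1,2,3,4-tetrahydronaphthalen-1-ol | COc1cccc2c1[C@H](c1ccc3cccc(OC)c3c1O)CC[C@@H]2O
F6 | step 1 | 1-methoxy-8-(methoxymethoxy)naphthalene | COCOc1cccc2cccc(OC)c12
F7 | step 1 | [8-methoxy-1-(methoxymethoxy)naphthalen-2-yl]lithium | COCOc1c([Li])ccc2cccc(OC)c12
F8 | step 1 | rac-(2-bromo-6-methoxyphenyl)[8-methoxy-1-(methoxymethoxy)naphthalen-2-yl]methanol | COCOc1c(C(O)c2c(Br)cccc2OC)ccc2cccc(OC)c12
F9 | step 10 | (1R,4R)-5-methoxy-4-[8-methoxy-1-(methoxymethoxy)naphthalen-2-yl]-1,2,3,4-tetrahydronaphthalen-1-ol | COc1cccc2c1[C@@H](c1ccc3cccc(OC)c3c1OCOC)CC[C@H]2O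
F10 | step 10 | (1S,4R)-5-methoxy-4-[8-methoxy-1-(methoxymethoxy)naphthalen-2-yl]-1,2,3,4-tetrahydronaphthalen-1-yl 4-nitrobenzoate | COc1cccc2c1[C@@H](c1ccc3cccc(OC)c3c1OCOC)CC[C@@H]2OC(=O)c1ccc(cc1)[N+](=O)[O-]
F11 | step 10 | (1S,4R)-4-(1-hydroxy-8-methoxynaphthalen-2-yl)-5-methoxy-1,2,3,4-tetrahydronaphthalen-1-yl 4-nitrobenzoate | COc1cccc2c1[C@@H](c1ccc3cccc(OC)c3c1O)CC[C@@H]2OC(=O)c1ccc(cc1)[N+](=O)[O-]
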